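## Retrosynthetic overview

1. Target quinone ⇒ 2-alkyl-6-methylphenol: the last step is a para C–O oxidation of the phenol ring with (KSO3)2NO.
2. (8S,9S)-Diol ⇒ all-E C6–C11 conjugated triene: catalytic enantioselective syn-1,2-dioxygenation of the central C8=C9 bond with a cyclic diacyl peroxide (both C–O bonds and both stereocentres in one step).
3. Triene ⇒ C1–C8 aryl enal + diethyl geranylphosphonate (Horner–Wadsworth–Emmons, C8=C9).
4. Enal ⇒ o-cresol + geranyl bromide (ortho C-geranylation, silyl ether, SeO2 oxidation of the terminal E-methyl).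
5. Rings: none is built; the carbocycle is that of o-cresol. A temporary seven-membered diester ring forms in the key step and is opened before the quinone oxidation.

Assumption: the (1S,4S,5S)-sulfide of the step 7 fallback is taken to give the (8S,9S) series; if the sense of induction is the opposite, the mirror-image sulfide is used. In step 7 itself, the ligand enantiomer that gives the (8S,9S) series is chosen by trial.

## Route

Step 1
Reactants: 1 o-cresol (2-methylphenol); 2 geranyl bromide [(2E)-1-bromo-3,7-dimethylocta-2,6-diene]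
Product: 4 2-[(2E)-3,7-dimethylocta-2,6-dien-1-yl]-6-methylphenol, via sodium 2-methylphenolate 3 (not isolated)
Conditions: NaH (1.0 equiv), toluene, 0 °C; then 2 (0.8 equiv), rt, 16 h
Reagents that add atoms: none
Why: ortho-selective C-allylation of a sodium phenoxide held as a tight ion pair in a non-polar solvent, by SN2 at the primary allylic carbon so that the 2E geometry is kept (O-geranyl ether and para isomer are separable by-products).

Step 2
Reactants: 4 2-[(2E)-3,7-dimethylocta-2,6-dien-1-yl]-6-methylphenol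
Product: 5 tert-butyl{2-[(2E)-3,7-dimethylocta-2,6-dien-1-yl]-6-methylphenoxy}dimethylsilane
Conditions: TBSCl, imidazole, DMF, 40 °C
Reagents that add atoms: tert-butyldimethylsilyl chloride, CC(C)(C)[Si](C)(C)Cl
Why: standard silyl ether formation, which shields the phenol from peroxide oxidation and chroman formation in step 3 and from the base of step 5.

Step 3
Reactants: 5 tert-butyl{2-[(2E)-3,7-dimethylocta-2,6-dien-1-yl]-6-methylphenoxy}dimethylsilane
Product: 7 (2E,6E)-8-{2-[(tert-butyldimethylsilyl)oxy]-3-methylphenyl}-2,6-dimethylocta-2,6-dienal, via allylic alcohol 6 (not isolated)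
Conditions: SeO2 (0.3 equiv), t-BuOOH (3 equiv), salicylic acid (0.1 equiv), CH2Cl2, 0 °C to rt; filter; then MnO2, CH2Cl2, rt
Reagents that add atoms: tert-butyl hydroperoxide, CC(C)(C)OO (its oxygen is delivered through catalytic selenium dioxide, O=[Se]=O)
Why: Riley-type allylic oxidation (ene reaction, then [2,3]-sigmatropic shift) attacks the E-methyl of the terminal isopropylidene, and MnO2 converges the alcohol/aldehyde mixture to the E-enal, which fixes the later 6E geometry.

Step 4
Reactants: 2 geranyl bromide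
Product: 8 diethyl [(2E)-3,7-dimethylocta-2,6-dien-1-yl]phosphonate
Conditions: P(OEt)3 (neat), 130 °C, EtBr distilled off
Reagents that add atoms: triethyl phosphite, CCOP(OCC)OCC
Why: Michaelis–Arbuzov reaction at the primary allylic bromide, with the 2E alkene retained.

Step 5
Reactants: 8 diethyl [(2E)-3,7-dimethylocta-2,6-dien-1-yl]phosphonate; 7 (2E,6E)-8-{2-[(tert-butyldimethylsilyl)oxy]-3-methylphenyl}-2,6-dimethylocta-2,6-dienal
Product: 10 tert-butyl{2-[(2E,6E,8E,10E)-3,7,11,15-tetramethylhexadeca-2,6,8,10,14-pentaen-1-yl]-6-methylphenoxy}dimethylsilane, via lithiated phosphonate 9 (not isolated)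
Conditions: 8, n-BuLi, THF, −78 °C; then 7, DMPU, −78 °C to rt
Reagents that add atoms: none
Why: Horner–Wadsworth–Emmons olefination in which the lithiated allylic phosphonate attacks the enal through its α-carbon and eliminates lithium diethyl phosphate to give the new C8=C9 bond E, completing the all-E conjugated triene.

Step 6
Reactants: 11 cyclopropane-1,1-dicarboxylic acid
Product: 12 5,6-dioxaspiro[2.4]heptane-4,7-dione (cyclopropyl malonoyl peroxide)
Conditions: urea·H2O2 (3 equiv), MeSO3H, rt, 18 h
Reagents that add atoms: urea–hydrogen peroxide, NC(N)=O.OO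
Why: acid-mediated dehydrative peroxidation of a 1,1-diacid, the established one-step preparation of this bench-stable cyclic diacyl peroxide.

Step 7
Reactants: 10 tert-butyl{2-[(2E,6E,8E,10E)-3,7,11,15-tetramethylhexadeca-2,6,8,10,14-pentaen-1-yl]-6-methylphenoxy}dimethylsilane; 12 cyclopropyl malonoyl peroxide
Product: 13 (2'S,3'S)-spiro[cyclopropane-1,6'-[1,4]dioxepane]-5',7'-dione carrying at C3' the (1E,5E)-7-{2-[(tert-butyldimethylsilyl)oxy]-3-methylphenyl}-1,5-dimethylhepta-1,5-dienyl group and at C2' the (1E)-2,6-dimethylhepta-1,5-dienyl group (the cyclic cyclopropane-1,1-dicarboxylate of the 8S,9S-diol)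
Conditions: Pd2(dba)3 (5 mol%), enantiopure t-Bu-BOX [2,2'-(propane-2,2-diyl)bis(4-tert-butyl-4,5-dihydrooxazole), 12 mol%, whichever enantiomer delivers 13], 12 (1.2 equiv, present from the start), 4 Å MS, toluene, 0 °C, dark; cold silica filtration
Reagents that add atoms: none
Why: Proposed new method: zerovalent palladium inserts into the weak O–O bond of 12 to give a six-membered divalent palladium malonate chelate, which binds the only 1,2-disubstituted alkene of 10 (C8=C9) and adds across it by inner-sphere syn-oxypalladation, the one insertion that leaves an η3-allyl stabilised by a flanking trisubstituted alkene; the tethered second carboxylate then closes on the adjacent secondary allyl carbon by C–O reductive elimination (a seven-membered diester instead of a nine-membered 1,4-adduct or attack at a fully substituted carbon), so both oxygens arrive from the same palladium on one face of the E-alkene and give the threo diester, the face being chosen by the C2-symmetric bis(oxazoline) to set 8S and 9S, while the isolated trisubstituted alkenes cannot form an allyl and stay untouched; closest known reaction type: the zerovalent-palladium-catalysed diamination of conjugated dienes and trienes at the internal double bond with di-tert-butyldiaziridinone, together with the known oxidative addition of diacyl peroxides to zerovalent palladium and the uncatalysed syn-dihydroxylation of styrenes with malonoyl peroxides.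

Step 8
Reactants: 13 cyclic cyclopropane-1,1-dicarboxylate of the 8S,9S-diol (aryl TBS ether)
Product: 14 2-[(2E,6E,8S,9S,10E)-8,9-dihydroxy-3,7,11,15-tetramethylhexadeca-2,6,10,14-tetraen-1-yl]-6-methylphenol
Conditions: K2CO3, MeOH/THF 3:1, rt
Reagents that add atoms: none
Why: base-catalysed transesterification cleaves both acyl C–O bonds of the diester and the same medium removes the aryl silyl ether, with no bond to C8 or C9 broken, so the configuration is kept.

Step 9
Reactants: 14 2-[(2E,6E,8S,9S,10E)-8,9-dihydroxy-3,7,11,15-tetramethylhexadeca-2,6,10,14-tetraen-1-yl]-6-methylphenol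
Product: 15 2-[(2E,6E,8S,9S,10E)-8,9-dihydroxy-3,7,11,15-tetramethylhexadeca-2,6,10,14-tetraen-1-yl]-6-methylcyclohexa-2,5-diene-1,4-dione (target)
Conditions: (KSO3)2NO (3 equiv), KH2PO4 buffer (pH 6.5), acetone/H2O, 0 °C to rt
Reagents that add atoms: dipotassium nitrosodisulfonate (Fremy's salt), [K+].[K+].[O]N(S(=O)(=O)[O-])S(=O)(=O)[O-]
Why: Teuber oxidation, in which the nitroxyl radical forms the phenoxyl radical and a second equivalent delivers oxygen to the free para carbon, giving the 2,6-dialkyl-1,4-benzoquinone under neutral conditions that leave the allylic diol and the alkenes alone.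

## Compound list

1 | o-cresol (2-methylphenol) | Cc1ccccc1O | starting material
2 | geranyl bromide, (2E)-1-bromo-3,7-dimethylocta-2,6-diene | CC(C)=CCC/C(C)=C/CBr | starting material
3 | sodium 2-methylphenolate | Cc1ccccc1[O-].[Na+] | intermediate
4 | 2-[(2E)-3,7-dimethylocta-2,6-dien-1-yl]-6-methylphenol | CC(C)=CCC/C(C)=C/Cc1cccc(C)c1O | intermediate
5 | tert-butyl{2-[(2E)-3,7-dimethylocta-2,6-dien-1-yl]-6-methylphenoxy}dimethylsilane | CC(C)=CCC/C(C)=C/Cc1cccc(C)c1O[Si](C)(C)C(C)(C)C | intermediate
6 | (2E,6E)-8-{2-[(tert-butyldimethylsilyl)oxy]-3-methylphenyl}-2,6-dimethylocta-2,6-dien-1-ol | OC/C(C)=C/CC/C(C)=C/Cc1cccc(C)c1O[Si](C)(C)C(C)(C)C | intermediate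
7 | (2E,6E)-8-{2-[(tert-butyldimethylsilyl)oxy]-3-methylphenyl}-2,6-dimethylocta-2,6-dienal | O=C/C(C)=C/CC/C(C)=C/Cc1cccc(C)c1O[Si](C)(C)C(C)(C)C | intermediate
8 | diethyl [(2E)-3,7-dimethylocta-2,6-dien-1-yl]phosphonate | CC(C)=CCC/C(C)=C/CP(=O)(OCC)OCC | intermediate
9 | lithium salt of the α-carbanion of diethyl geranylphosphonate | CC(C)=CCC/C(C)=C/[CH-]P(=O)(OCC)OCC.[Li+] | intermediate
10 | tert-butyl{2-[(2E,6E,8E,10E)-3,7,11,15-tetramethylhexadeca-2,6,8,10,14-pentaen-1-yl]-6-methylphenoxy}dimethylsilane | CC(C)=CCC/C(C)=C/C=C/C(C)=C/CC/C(C)=C/Cc1cccc(C)c1O[Si](C)(C)C(C)(C)C | intermediate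
11 | cyclopropane-1,1-dicarboxylic acid | OC(=O)C1(CC1)C(=O)O | starting material
12 | 5,6-dioxaspiro[2.4]heptane-4,7-dione (cyclopropyl malonoyl peroxide) | O=C1OOC(=O)C12CC2 | intermediate
13 | (2'S,3'S)-2',3'-disubstituted spiro[cyclopropane-1,6'-[1,4]dioxepane]-5',7'-dione (cyclic cyclopropane-1,1-dicarboxylate of the 8S,9S-diol, aryl TBS ether) | CC(C)=CCC/C(C)=C/[C@@H]1OC(=O)C2(CC2)C(=O)O[C@H]1/C(C)=C/CC/C(C)=C/Cc1cccc(C)c1O[Si](C)(C)C(C)(C)C | intermediate
14 | 2-[(2E,6E,8S,9S,10E)-8,9-dihydroxy-3,7,11,15-tetramethylhexadeca-2,6,10,14-tetraen-1-yl]-6-methylphenol | CC(C)=CCC/C(C)=C/[C@H](O)[C@@H](O)/C(C)=C/CC/C(C)=C/Cc1cccc(C)c1O | intermediate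
15 | 2-[(2E,6E,8S,9S,10E)-8,9-dihydroxy-3,7,11,15-tetramethylhexadeca-2,6,10,14-tetraen-1-yl]-6-methylcyclohexa-2,5-diene-1,4-dione | CC(C)=CCC/C(C)=C/[C@H](O)[C@@H](O)/C(C)=C/CC/C(C)=C/CC1=CC(=O)C=C(C)C1=O | target

## Step count and risks

Total step count: 9 (steps 4 and 6 are side branches).
Longest linear sequence: 7 steps (1, 2, 3, 5, 7, 8, 9 from o-cresol).

Three steps most likely to fail:

Step 3 (SeO2 oxidation). The internal C2=C3 alkene can compete, and over-oxidation or low conversion would cut the yield. The fallback sets out from 5 and comes back at 7. It replaces C–H oxidation by alkene metathesis: cross-metathesis of the terminal isopropylidene of 5 with methacrolein (second-generation Hoveyda–Grubbs catalyst, CH2Cl2, 40 °C) gives the E-enal 7 directly. It makes no new compound (F0).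

Step 5 (Horner–Wadsworth–Emmons). The risks are γ-attack of the allylic anion, incomplete E-selectivity at C8=C9, and E/Z leakage of the geranyl 2,3-alkene in the delocalised anion. The fallback sets out from 7 and comes back at 10, and moves the disconnection to C9–C10. Takai iodo-olefination of 7 (CrCl2, CHI3, THF, 0 °C) gives tert-butyl{2-[(2E,6E,8E)-9-iodo-3,7-dimethylnona-2,6,8-trien-1-yl]-6-methylphenoxy}dimethylsilane F1. Zirconium-catalysed carboalumination of purchased 6-methylhept-5-en-1-yne (AlMe3, Cp2ZrCl2, CH2Cl2, rt) gives [(1E)-2,6-dimethylhepta-1,5-dien-1-yl]dimethylalane F2. Alkenyl–alkenyl cross-coupling of the two (Pd(PPh3)4, 5 mol%, THF, rt; Negishi coupling) joins them with retention of both geometries to give 10.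

Step 7 (the proposed dioxygenation). It may fail through uncatalysed oxidation of the trisubstituted alkenes by 12, outer-sphere carboxylate attack giving the erythro diester, re-ionisation of the bis-allylic diester by zerovalent palladium, or low enantioselectivity. The fallback uses known chemistry, sets out from 7 (with 2) and comes back at 14.
- Geranyl bromide 2, (1S,4S,5S)-isothiocineole and NaBF4 (CH2Cl2/H2O, rt) give the S-geranyl isothiocineolium tetrafluoroborate F3.
- Its ylide (KOH, MeCN/H2O 9:1, 0 °C) adds to 7 in an asymmetric sulfur-ylide epoxidation to give the trans-(8S,9S)-divinyl epoxide F4.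
- Pd(PPh3)4 (5 mol%) under CO2 (1 atm, THF, 0 °C) opens the vinyl epoxide through a π-allyl/carbonate ion pair with double inversion (net retention, whichever allylic carbon ionises) to give the trans-(8S,9S) cyclic carbonate F5.
- K2CO3 in MeOH then removes the carbonate and the aryl silyl ether to give 14.

Further compounds
F0 | step 3 | none | none
F1 | step 5 | tert-butyl{2-[(2E,6E,8E)-9-iodo-3,7-dimethylnona-2,6,8-trien-1-yl]-6-methylphenoxy}dimethylsilane | I/C=C/C(C)=C/CC/C(C)=C/Cc1cccc(C)c1O[Si](C)(C)C(C)(C)C
F2 | step 5 | [(1E)-2,6-dimethylhepta-1,5-dien-1-yl]dimethylalane | C[Al](C)/C=C(\C)CCC=C(C)C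
F3 | step 7 | S-[(2E)-3,7-dimethylocta-2,6-dien-1-yl] sulfonium tetrafluoroborate of (1S,4S,5S)-4,7,7-trimethyl-6-thiabicyclo[3.2.1]octane (exo S-alkyl) | C[C@H]1CC[C@H]2C[C@@H]1[S@+](C/C=C(\C)CCC=C(C)C)C2(C)C.F[B-](F)(F)F
F4 | step 7 | tert-butyl{2-[(2E,6E)-7-{(2S,3S)-3-[(1E)-2,6-dimethylhepta-1,5-dien-1-yl]oxiran-2-yl}-3-methylocta-2,6-dien-1-yl]-6-methylphenoxy}dimethylsilane (trans-8S,9S-divinyl epoxide) | CC(C)=CCC/C(C)=C/[C@@H]1O[C@H]1/C(C)=C/CC/C(C)=C/Cc1cccc(C)c1O[Si](C)(C)C(C)(C)C
F5 | step 7 | (4S,5S)-4-[(1E,5E)-7-{2-[(tert-butyldimethylsilyl)oxy]-3-methylphenyl}-1,5-dimethylhepta-1,5-dien-1-yl]-5-[(1E)-2,6-dimethylhepta-1,5-dien-1-yl]-1,3-dioxolan-2-one | CC(C)=CCC/C(C)=C/[C@@H]1OC(=O)O[C@H]1/C(C)=C/CC/C(C)=C/Cc1cccc(C)c1O[Si](C)(C)C(C)(C)C
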